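The earlier runs and the new flask stem from a simulated flask with made-up constants; noise was put on by code.

The pitfall in this kinetic resolution was to fit a full mechanism to readings that scatter by 1 percentage point, when the earlier runs varied catalyst and the right-handed product was never read.

| setting | green | amber | ochre | Wednesday's | Monday's |
|---|---|---|---|---|---|
| left-handed substrate | 0.10 M | 0.10 M | 0.10 M | 0.10 M | 0.10 M |
| right-handed substrate | 0.10 M | 0.10 M | 0.10 M | 0.10 M | 0.10 M |
| solid reagent | 0.20 M | 0.20 M | 0.20 M | 0.200 M | 0.200 M |
| catalyst | 3.5 mM | 6.7 mM | 6.1 mM | 5.0 mM | 7.5 mM |
| remark | run made earlier | run made earlier | run made earlier |  |  |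
| time |  |  |  | 20 min | 20 min |

| run | time / min | left-handed product / % | left-handed substrate / % |
|---|---|---|---|
| green | 2.00 | 0.8 | 48.1 |
| green | 5.00 | 1.0 | 47.5 |
| green | 10.0 | 6.1 | 46.3 |
| green | 15.0 | 7.4 | 43.0 |
| green | 20.0 | 8.9 | 40.0 |
| amber | 1.50 | 0 | 48.7 |
| amber | 3.00 | 1.7 | 48.3 |
| amber | 6.00 | 4.7 | 45.0 |
| amber | 10.0 | 8.4 | 41.1 |
| amber | 20.0 | 17.1 | 32.9 |
| ochre | 4.00 | 4.1 | 47.9 |
| ochre | 8.00 | 4.4 | 44.3 |
| ochre | 12.0 | 9.2 | 40.1 |
| ochre | 15.0 | 12.7 | 37.6 |
| ochre | 20.0 | 16.1 | 34.9 |

(standard deviation of a reading: 1 percentage point)

- catalyst is single-handed; left-handed substrate and right-handed substrate are mirror images of each other, charged as a racemate, each of them at the stated concentration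
- given per volume of solution although it is solid: solid reagent
- at the start none of the solid reagent is in solution

- which of the two there is more of at the end, Wednesday's (right-handed product / left-handed product)
- which of the two there is more of at the end, Monday's (right-handed product / left-handed product)
- left-handed product at the end, in percent of the left-handed substrate and right-handed substrate together charged, Wednesday's
- left-handed product at the end, in percent of the left-handed substrate and right-handed substrate together charged, Monday's

I first asked which given numbers had to be known well. Time did: the left-handed product readings of the amber run rose by 8.7 points over its last 10.0 min. Catalyst did too: from the green run to the amber run it rose 1.91-fold and the last product reading 1.92-fold. Solid reagent did not need to be. Counting one solid reagent per product, and as much again for the unread right-handed product, I estimated the use in the amber run at 0.0684 M, less than the 0.20 M charged.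

So I summed the three runs, with P the left-handed product at 20 min and c the catalyst charged:

g = ΣP / Σc = 0.0258 mM⁻¹

This g, read from scattered readings, is the yield per catalyst, the fraction of both substrates charged that became left-handed product by that time, per unit of catalyst.

Wednesday's: g × 5.0 mM = 12.9%

Monday's: g × 7.5 mM = 19.4%

The forecast gave 13% for Wednesday's and 18.7% for Monday's, which is lower than my Monday figure, judging the loss “nearly proportional to catalyst, with slight flattening”. It named the left-handed product as the larger in both flasks, and I had no reading to set against that.

Wednesday's gave 13.4% of left-handed product against 5.77% of right-handed product, and Monday's gave 17.9% against 8.01%, so the forecast held.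

    solid reagent ⇌ coupling partner, rate k1*(cs1 - [coupling partner]) while solid is left; crystals form when [coupling partner] > cs1 (solubility = 0.0590 M, k = 0.00440 s⁻¹)
    coupling partner + catalyst + right-handed substrate → catalyst + right-handed product (k = 1.10 M⁻² s⁻¹)
    coupling partner + catalyst + left-handed substrate → catalyst + left-handed product (k = 2.80 M⁻² s⁻¹)
    catalyst ⇌ dormant form (K = 1.70, k = 0.00280 s⁻¹)

In Wednesday's flask, catalyst and dormant form relaxed by their own step alone, both ways together, with a half-life of 2.60 min, much shorter than the 20 min of the run. At that time catalyst stood at 37.3% of its charge in Wednesday's and 37.3% in Monday's, with coupling partner at 0.0518 M and 0.0496 M. The yield per catalyst came to 0.0268 mM⁻¹ in Wednesday's and 0.0239 mM⁻¹ in Monday's. For a further flask like Wednesday's but with 0.0030 M of catalyst, g gives 7.74%, and that flask gave 8.92%.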